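The plan rests on recognising that C3 of ring B (O1, C2, C3, C3a, C7a), its ring A neighbour C3a and the CH2OH carbon are C3, C4a and the carbonyl carbon C4 of a flavanone, so the dihydrobenzofuran is disconnected to its six-membered homologue. In one operation, trivalent iodine oxidation shifts C4a of ring A from C4 to C3: the C3–C3a bond forms, ring B closes by contraction, C4 is extruded as the ester and C3 is set trans to C2. The precursor is an enantiopure (2S)-6-bromo-8-methoxyflavanone, made by asymmetric conjugate addition to a chromone, whose syringyl ring C is deactivated as its methanesulfonate.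

Key step: step 6

Assumption: the pyridine-oxazoline ligand is taken to show on chromones the facial preference it shows on 3-substituted cyclohexenones, which assigns the (R)-ligand to the (2S)-flavanone; if the first batch proves otherwise, the antipodal ligand is used with no other change.

Remark: C3 is S in ester 11 and R in alcohol 12 and the target; the geometry (2,3-trans) is the same, only the sequence-rule priorities change.

Step 1
Reactants: 1 1-(2-hydroxy-3-methoxyphenyl)ethanone
Product: 2 1-(5-bromo-2-hydroxy-3-methoxyphenyl)ethanone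
Conditions: NBS (1.05 equiv), MeCN, 0 °C to rt
Reagents that add atoms: N-bromosuccinimide, O=C1CCC(=O)N1Br
Why: Electrophilic aromatic bromination should go to C5, para to the phenol, because both positions ortho to the hydroxyl group are substituted and the remaining positions are deactivated by the acetyl group.

Step 2
Reactants: 2 1-(5-bromo-2-hydroxy-3-methoxyphenyl)ethanone
Product: 4 6-bromo-8-methoxy-4H-chromen-4-one, via enaminone 3 (not isolated)
Conditions: Me2NCH(OMe)2, toluene, 100 °C; evaporate; conc. HCl, CH2Cl2, 40 °C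
Reagents that add atoms: N,N-dimethylformamide dimethyl acetal, COC(OC)N(C)C
Why: Condensation of the methyl ketone with the amide acetal gives the enaminone, and acid-promoted addition of the phenol to its β-carbon with loss of dimethylamine closes the pyranone (enaminone chromone synthesis).

Step 3
Reactants: 5 2,6-dimethoxy-4-(4,4,5,5-tetramethyl-1,3,2-dioxaborolan-2-yl)phenol
Product: 6 2,6-dimethoxy-4-(4,4,5,5-tetramethyl-1,3,2-dioxaborolan-2-yl)phenyl methanesulfonate
Conditions: MsCl, Et3N, CH2Cl2, 0 °C
Reagents that add atoms: methanesulfonyl chloride, CS(=O)(=O)Cl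
Why: O-Sulfonylation of the phenol installs an electron-withdrawing sulfonate that is stable to acid, to palladium catalysis and to hydride, while the pinacol boronate is inert to these conditions.

Step 4
Reactants: 6 2,6-dimethoxy-4-(4,4,5,5-tetramethyl-1,3,2-dioxaborolan-2-yl)phenyl methanesulfonate
Product: 7 [3,5-dimethoxy-4-(methylsulfonyloxy)phenyl]boronic acid
Conditions: NaIO4, NH4OAc, acetone/H2O, rt
Reagents that add atoms: water, O
Why: The boronate equilibrates with the boronic acid in aqueous medium and NaIO4 removes the released pinacol by glycol cleavage (Malaprade reaction), which drives the hydrolysis to the free boronic acid needed for transmetalation.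

Step 5
Reactants: 4 6-bromo-8-methoxy-4H-chromen-4-one; 7 [3,5-dimethoxy-4-(methylsulfonyloxy)phenyl]boronic acid
Product: 8 (2S)-6-bromo-2-[3,5-dimethoxy-4-(methylsulfonyloxy)phenyl]-8-methoxy-2,3-dihydro-4H-chromen-4-one
Conditions: 7 (2 equiv), Pd(OCOCF3)2 (5 mol%), (R)-4-tert-butyl-2-(pyridin-2-yl)-4,5-dihydrooxazole (6 mol%), NH4PF6 (30 mol%), H2O (5 equiv), ClCH2CH2Cl, 60 °C
Reagents that add atoms: none
Why: In this palladium-catalysed asymmetric conjugate addition of an arylboronic acid, the aryl–palladium species carrying the chiral pyridine-oxazoline inserts across C2=C3 on the face left open by the tert-butyl group, which sets C2 as S, and because the cycle stays at divalent palladium the C–Br bond should not be touched.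

Step 6
Reactants: 8 (2S)-6-bromo-2-[3,5-dimethoxy-4-(methylsulfonyloxy)phenyl]-8-methoxy-2,3-dihydro-4H-chromen-4-one
Product: 11 methyl (2S,3S)-5-bromo-2-[3,5-dimethoxy-4-(methylsulfonyloxy)phenyl]-7-methoxy-2,3-dihydro-1-benzofuran-3-carboxylate, via enol ether 9 (not isolated), via ketal iodane 10 (not isolated)
Conditions: PhI(OAc)2 (1.3 equiv), HC(OMe)3/MeOH, conc. H2SO4, 0 °C to rt; aq NaHCO3
Reagents that add atoms: methanol, CO; trimethyl orthoformate, COC(OC)OC (either supplies the ester methoxy group)
Why: Acid and orthoformate convert the ketone into its dimethyl ketal and the 4-methoxy enol ether 9, which the electrophilic trivalent iodine reagent attacks at C3 anti to the equatorial C2 aryl group to give ketal iodane 10, whose C3–I bond lies antiperiplanar to the C4–C4a ring bond. Departure of iodobenzene is assisted by a 1,2-shift of the ring A carbon C4a from C4 to C3 through a spiro phenonium-like transition state, and the dimethoxycarbenium ion left at the former C4 collapses to the methyl ester; this is the known oxidative ring contraction of flavanones with trivalent iodine or Tl(NO3)3 in methanol/orthoformate. Ring B is thus closed by contraction of the pyranone and not by a cyclisation, the C3–C3a bond being made by the migrating carbon (formally 3-exo-tet attack of C4a on C3 followed by C4–C4a cleavage). The new C3 centre is controlled by C2: substitution at C3 inverts the anti C–I bond and so places CO2Me trans to the aryl group, which is also the thermodynamically preferred ester, while C2 is not involved and keeps the configuration set in step 5. The step needs ring A migration to win over migration of ring C from C2, over elimination to the flavone and over acid-induced C2–O1 opening; the mesylate makes ring C a poor migrating group and destabilises a cation at C2, O1 ortho to C4a makes ring A migrate readily, bromine sits meta to C4a where it cannot withdraw by resonance, and the ketalising medium removes the free carbonyl group that ring opening requires.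

Step 7
Reactants: 11 methyl (2S,3S)-5-bromo-2-[3,5-dimethoxy-4-(methylsulfonyloxy)phenyl]-7-methoxy-2,3-dihydro-1-benzofuran-3-carboxylate
Product: 12 4-[(2S,3R)-5-bromo-3-(hydroxymethyl)-7-methoxy-2,3-dihydro-1-benzofuran-2-yl]-2,6-dimethoxyphenyl methanesulfonate
Conditions: LiBH4, THF, 0 °C to rt; aq NH4Cl
Reagents that add atoms: none
Why: Chemoselective ester reduction with LiBH4 should give the primary alcohol without touching the aryl bromide or the aryl mesylate, and it removes the acidic C3–H before any basic step so that neither centre can be scrambled.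

Step 8
Reactants: 12 4-[(2S,3R)-5-bromo-3-(hydroxymethyl)-7-methoxy-2,3-dihydro-1-benzofuran-2-yl]-2,6-dimethoxyphenyl methanesulfonate; 13 methyl acrylate
Product: 14 methyl (2E)-3-[(2S,3R)-2-[3,5-dimethoxy-4-(methylsulfonyloxy)phenyl]-3-(hydroxymethyl)-7-methoxy-2,3-dihydro-1-benzofuran-5-yl]prop-2-enoate
Conditions: Pd(OAc)2 (5 mol%), P(o-tol)3 (12 mol%), Et3N, DMF, 95 °C
Reagents that add atoms: none
Why: In the Mizoroki–Heck reaction, oxidative addition of zerovalent palladium at the unhindered C5–Br bond, syn insertion of the acrylate and syn β-hydride elimination should give the E cinnamate, while the hindered aryl mesylate and the free alcohol are inert to this catalyst.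

Step 9
Reactants: 14 methyl (2E)-3-[(2S,3R)-2-[3,5-dimethoxy-4-(methylsulfonyloxy)phenyl]-3-(hydroxymethyl)-7-methoxy-2,3-dihydro-1-benzofuran-5-yl]prop-2-enoate
Product: 15 (2E)-3-[(2S,3R)-2-(4-hydroxy-3,5-dimethoxyphenyl)-3-(hydroxymethyl)-7-methoxy-2,3-dihydro-1-benzofuran-5-yl]prop-2-enoic acid
Conditions: 2 M aq KOH, MeOH/THF, rt then 55 °C, Ar; 1 M HCl to pH 3, 0 °C
Reagents that add atoms: potassium hydroxide, [K+].[OH-] (its oxygen becomes the carboxyl OH)
Why: Saponification of the methyl ester and attack of hydroxide or methoxide at the sulfur of the aryl mesylate should release acid and phenol in one operation, and with CH2OH instead of an ester at C3 there is no acidic C3–H through which base could open ring B.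

Compound list
1 | 1-(2-hydroxy-3-methoxyphenyl)ethanone | CC(=O)c1cccc(OC)c1O | starting material
2 | 1-(5-bromo-2-hydroxy-3-methoxyphenyl)ethanone | CC(=O)c1cc(Br)cc(OC)c1O | intermediate
3 | (2E)-1-(5-bromo-2-hydroxy-3-methoxyphenyl)-3-(dimethylamino)prop-2-en-1-one (enaminone, formed in the flask) | CN(C)/C=C/C(=O)c1cc(Br)cc(OC)c1O | intermediate
4 | 6-bromo-8-methoxy-4H-chromen-4-one | COc1cc(Br)cc2c(=O)ccoc12 | intermediate
5 | 2,6-dimethoxy-4-(4,4,5,5-tetramethyl-1,3,2-dioxaborolan-2-yl)phenol | COc1cc(B2OC(C)(C)C(C)(C)O2)cc(OC)c1O | starting material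
6 | 2,6-dimethoxy-4-(4,4,5,5-tetramethyl-1,3,2-dioxaborolan-2-yl)phenyl methanesulfonate | COc1cc(B2OC(C)(C)C(C)(C)O2)cc(OC)c1OS(C)(=O)=O | intermediate
7 | [3,5-dimethoxy-4-(methylsulfonyloxy)phenyl]boronic acid | COc1cc(B(O)O)cc(OC)c1OS(C)(=O)=O | intermediate
8 | (2S)-6-bromo-2-[3,5-dimethoxy-4-(methylsulfonyloxy)phenyl]-8-methoxy-2,3-dihydro-4H-chromen-4-one | COc1cc([C@H]2Oc3c(OC)cc(Br)cc3C(=O)C2)cc(OC)c1OS(C)(=O)=O | intermediate
9 | (2S)-6-bromo-2-[3,5-dimethoxy-4-(methylsulfonyloxy)phenyl]-4,8-dimethoxy-2H-chromene (enol ether, formed in the flask) | COc1cc([C@H]2Oc3c(OC)cc(Br)cc3C(OC)=C2)cc(OC)c1OS(C)(=O)=O | intermediate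
10 | (2R,3R)-3-[acetoxy(phenyl)-λ3-iodanyl]-6-bromo-2-[3,5-dimethoxy-4-(methylsulfonyloxy)phenyl]-4,4,8-trimethoxychromane (ketal iodane, formed in the flask; C–I anti to the C2 aryl group, C2 geometry as in 8) | COc1cc([C@H]2Oc3c(OC)cc(Br)cc3C(OC)(OC)[C@@H]2I(OC(C)=O)c4ccccc4)cc(OC)c1OS(C)(=O)=O | intermediate
11 | methyl (2S,3S)-5-bromo-2-[3,5-dimethoxy-4-(methylsulfonyloxy)phenyl]-7-methoxy-2,3-dihydro-1-benzofuran-3-carboxylate (2,3-trans) | COc1cc([C@H]2Oc3c(OC)cc(Br)cc3[C@@H]2C(=O)OC)cc(OC)c1OS(C)(=O)=O | intermediate
12 | 4-[(2S,3R)-5-bromo-3-(hydroxymethyl)-7-methoxy-2,3-dihydro-1-benzofuran-2-yl]-2,6-dimethoxyphenyl methanesulfonate | COc1cc([C@H]2Oc3c(OC)cc(Br)cc3[C@@H]2CO)cc(OC)c1OS(C)(=O)=O | intermediate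
13 | methyl acrylate | C=CC(=O)OC | starting material
14 | methyl (2E)-3-[(2S,3R)-2-[3,5-dimethoxy-4-(methylsulfonyloxy)phenyl]-3-(hydroxymethyl)-7-methoxy-2,3-dihydro-1-benzofuran-5-yl]prop-2-enoate | COc1cc([C@H]2Oc3c(OC)cc(/C=C/C(=O)OC)cc3[C@@H]2CO)cc(OC)c1OS(C)(=O)=O | intermediate
15 | (2E)-3-[(2S,3R)-2-(4-hydroxy-3,5-dimethoxyphenyl)-3-(hydroxymethyl)-7-methoxy-2,3-dihydro-1-benzofuran-5-yl]prop-2-enoic acid | COc1cc([C@H]2Oc3c(OC)cc(/C=C/C(=O)O)cc3[C@@H]2CO)cc(OC)c1O | target

Total step count: 9. Longest linear sequence: 7 steps (steps 1, 2, 5, 6, 7, 8, 9; the boronic acid branch, steps 3, 4, 5 to 9, is equally long).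

Steps most likely to fail

Step 6 (ring contraction). The rearrangement may be diverted by migration of the C2 aryl group, by elimination to the aromatic pyranone, or by acid-induced opening of the heterocycle with erosion of enantiopurity. The fallback reaches the same bond by a Wolff rearrangement and sets out from 8. The lithium enolate of 8 (LiN(SiMe3)2, THF, −78 °C) is acylated with CF3CO2CH2CF3 to the 3-trifluoroacetyl flavanone F1. Detrifluoroacetylative diazo transfer (MsN3, Et3N, MeCN, H2O) should then give the 3-diazo flavanone F2. Photolysis at 350 nm in MeOH moves the same ring A carbon from C4 to C3, and the ketene is trapped by methanol. This should give ester 11 together with its 2,3-cis epimer F3, and brief equilibration with catalytic NaOMe in MeOH at 0 °C converges the mixture on 11, where the route is rejoined.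

Step 5 (asymmetric conjugate addition). Facial selectivity may be insufficient or inverted for this substituted pair, and protodeboronation may outrun insertion. The fallback replaces the addition by a condensation and a resolution and sets out from 2. Syringaldehyde is mesylated (MsCl, Et3N) to 4-formyl-2,6-dimethoxyphenyl methanesulfonate F4. Acid-mediated Claisen–Schmidt condensation of 2 with F4 (HCl generated from SOCl2 in EtOH) gives the 2′-hydroxychalcone F5. Oxa-Michael cyclisation (NaOAc, EtOH, reflux) gives the racemic flavanone F6. Preparative chromatography on a chiral stationary phase delivers 8, where the route is rejoined; the unwanted enantiomer can be recycled through base-induced ring opening and reclosure.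

Step 9 (global hydrolysis). The hindered sulfonate may cleave incompletely, and forcing with hot hydroxide could let the liberated phenoxide open ring B at C2–O1, with epimerisation or degradation. The fallback separates the two cleavages and sets out from 14. LiOH in THF/H2O at rt hydrolyses only the methyl ester to the mesylated cinnamic acid F7. The mesylate is then removed without hydroxide or heat by sulfene elimination with excess LiN(i-Pr)2 (THF, −78 °C to 0 °C), and acidic work-up arrives at 15.

Further compounds
F1 | step 6 | (2S)-6-bromo-2-[3,5-dimethoxy-4-(methylsulfonyloxy)phenyl]-8-methoxy-3-(trifluoroacetyl)-2,3-dihydro-4H-chromen-4-one (C3 epimers and enol) | COc1cc([C@H]2Oc3c(OC)cc(Br)cc3C(=O)C2C(=O)C(F)(F)F)cc(OC)c1OS(C)(=O)=O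
F2 | step 6 | (2R)-6-bromo-3-diazo-2-[3,5-dimethoxy-4-(methylsulfonyloxy)phenyl]-8-methoxy-2,3-dihydro-4H-chromen-4-one (C2 geometry as in 8) | COc1cc([C@H]2Oc3c(OC)cc(Br)cc3C(=O)C2=[N+]=[N-])cc(OC)c1OS(C)(=O)=O
F3 | step 6 | methyl (2S,3R)-5-bromo-2-[3,5-dimethoxy-4-(methylsulfonyloxy)phenyl]-7-methoxy-2,3-dihydro-1-benzofuran-3-carboxylate (2,3-cis) | COc1cc([C@H]2Oc3c(OC)cc(Br)cc3[C@H]2C(=O)OC)cc(OC)c1OS(C)(=O)=O
F4 | step 5 | 4-formyl-2,6-dimethoxyphenyl methanesulfonate | COc1cc(C=O)cc(OC)c1OS(C)(=O)=O
F5 | step 5 | (2E)-1-(5-bromo-2-hydroxy-3-methoxyphenyl)-3-[3,5-dimethoxy-4-(methylsulfonyloxy)phenyl]prop-2-en-1-one | COc1cc(/C=C/C(=O)c2cc(Br)cc(OC)c2O)cc(OC)c1OS(C)(=O)=O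
F6 | step 5 | racemic 6-bromo-2-[3,5-dimethoxy-4-(methylsulfonyloxy)phenyl]-8-methoxy-2,3-dihydro-4H-chromen-4-one | COc1cc(C2Oc3c(OC)cc(Br)cc3C(=O)C2)cc(OC)c1OS(C)(=O)=O
F7 | step 9 | (2E)-3-[(2S,3R)-2-[3,5-dimethoxy-4-(methylsulfonyloxy)phenyl]-3-(hydroxymethyl)-7-methoxy-2,3-dihydro-1-benzofuran-5-yl]prop-2-enoic acid | COc1cc([C@H]2Oc3c(OC)cc(/C=C/C(=O)O)cc3[C@@H]2CO)cc(OC)c1OS(C)(=O)=O
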